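Everything rests on disconnecting the C3–C4 bond of the oxolane ring (O1, C2–C5). This bond joins two carbons that are each β to an oxygen, so no simple polar pairing makes it, and it carries the cis C9 hydroxymethyl/C7′ benzyl pair next to the C2 aryl centre. A titanocene(III) epoxide opening places a radical on C3, which closes 5-exo onto a styrene: one operation forms C3–C4, the ring and both new stereocentres under relay from C2, and the oxirane oxygen emerges as the C9 hydroxyl. The precursor is an enantiopure (oxiranyl)(3,4,5-trimethoxyphenyl)carbinol whose hydroxyl is etherified with the O-benzyl-protected (E)-cinnamyl unit.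

Key step: step 7

Remark on the chemistry: the oxolane is numbered O1, C2 (aryl), C3 (bearing C9H2OH), C4 (bearing the benzylic C7′H2), C5; the target is the (2R,3S,4S) isomer (aryl trans to C9, C9 cis to benzyl). Compounds 4 and 7 are racemates. It is assumed that the enantiomer of 7 consumed with L-(+)-DIPT is (R), the spatial counterpart of the fast-reacting (S)-alkyl vinyl carbinols, because aryl outranks vinyl in the CIP order. Equivalents and loadings are proposed values.

Step 1
Reactants: 1 3-hydroxy-4,5-dimethoxybenzaldehyde
Product: 2 3-(benzyloxy)-4,5-dimethoxybenzaldehyde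
Conditions: BnBr, K2CO3, DMF, rt
Reagents that add atoms: benzyl bromide, BrCc1ccccc1
Why: Williamson ether synthesis, in which the phenoxide formed with carbonate displaces bromide from benzyl bromide by SN2 while the aldehyde is untouched.

Step 2
Reactants: 2 3-(benzyloxy)-4,5-dimethoxybenzaldehyde; 3 vinylmagnesium bromide
Product: 4 rac-1-[3-(benzyloxy)-4,5-dimethoxyphenyl]prop-2-en-1-ol
Conditions: CH2=CHMgBr, THF, 0 °C; aqueous work-up
Reagents that add atoms: vinylmagnesium bromide (3), C=C[Mg]Br
Why: Grignard 1,2-addition to the aryl aldehyde gives the secondary allylic alcohol as a racemate, which does not matter because this carbinol centre is removed in step 3.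

Step 3
Reactants: 4 rac-1-[3-(benzyloxy)-4,5-dimethoxyphenyl]prop-2-en-1-ol
Product: 5 1-(benzyloxy)-5-[(1E)-3-bromoprop-1-en-1-yl]-2,3-dimethoxybenzene ((E)-cinnamyl bromide)
Conditions: PBr3 (0.4 equiv), Et2O, 0 °C; used crude
Reagents that add atoms: phosphorus tribromide, BrP(Br)Br
Why: Bromination with allylic transposition, in which PBr3 activates the secondary hydroxyl and the aryl-stabilised allyl cation/bromide pair (SN1/SN2′) collapses to the conjugated primary (E)-bromide, the thermodynamically preferred isomer, while the aryl ethers are inert at 0 °C.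

Step 4
Reactants: 6 3,4,5-trimethoxybenzaldehyde; 3 vinylmagnesium bromide
Product: 7 rac-1-(3,4,5-trimethoxyphenyl)prop-2-en-1-ol
Conditions: CH2=CHMgBr, THF, 0 °C; aqueous work-up
Reagents that add atoms: vinylmagnesium bromide (3), C=C[Mg]Br
Why: Grignard 1,2-addition gives the racemic aryl vinyl carbinol that the next step resolves and epoxidises in one operation.

Step 5
Reactants: 7 rac-1-(3,4,5-trimethoxyphenyl)prop-2-en-1-ol
Product: 8 (S)-[(2R)-oxiran-2-yl](3,4,5-trimethoxyphenyl)methanol (erythro epoxy alcohol)
Conditions: Ti(OiPr)4 (15 mol%), L-(+)-DIPT (20 mol%), t-BuOOH (0.45 equiv), 4 Å MS, CH2Cl2, −20 °C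
Reagents that add atoms: tert-butyl hydroperoxide, CC(C)(C)OO
Why: Sharpless kinetic resolution (titanium tartrate-catalysed asymmetric epoxidation of a secondary allylic alcohol): with L-(+)-DIPT the (R)-enantiomer of 7 should be epoxidised much faster than its antipode and on the face that gives the erythro epoxy alcohol, so that with the oxidant limited to below half an equivalent 8 is expected in high enantiomeric purity beside unchanged (S)-7; the carbinol centre (the future C2) is set by this choice of enantiomer, its descriptor becoming S only because oxiranyl now outranks aryl, and the oxirane centre is set by the tartrate-controlled face.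

Step 6
Reactants: 8 (S)-[(2R)-oxiran-2-yl](3,4,5-trimethoxyphenyl)methanol; 5 (E)-cinnamyl bromide
Product: 9 (2R)-2-[(S)-{[(2E)-3-[3-(benzyloxy)-4,5-dimethoxyphenyl]prop-2-en-1-yl]oxy}(3,4,5-trimethoxyphenyl)methyl]oxirane (epoxy cinnamyl ether)
Conditions: Ag2O (2 equiv), 5 (1.5 equiv), 4 Å MS, CH2Cl2, rt, dark
Reagents that add atoms: none
Why: Silver(I) oxide-mediated Williamson-type etherification, in which silver-assisted departure of bromide lets the neutral secondary hydroxyl attack the primary allylic terminus (conjugation retained), and because no free alkoxide is formed, Payne rearrangement, epoxide opening and epimerisation of the carbinol centre are avoided.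

Step 7
Reactants: 9 epoxy cinnamyl ether
Product: 11 [(2R,3S,4S)-4-[3-(benzyloxy)-4,5-dimethoxybenzyl]-2-(3,4,5-trimethoxyphenyl)oxolan-3-yl]methanol (O-benzyl ether of the target), via bis-titanium(IV) cyclised intermediate 10 (not isolated)
Conditions: Cp2TiCl2 (2.5 equiv), Zn dust, THF, rt, the green Cp2TiCl solution added slowly to 9; then 1 M HCl
Reagents that add atoms: none
Why: Cp2TiCl transfers one electron to the oxirane of 9 and cleaves its C3–O bond, leaving the oxygen on C9 as a titanium(IV) alkoxide and a secondary radical on C3 (the oxirane configuration is lost here); the radical adds to the styrene carbon C4, and the benzylic C7′ radical so formed is reduced by a second titanium(III) to give 10, which the acid work-up protonates at C7′ and O9. The closest known reaction type is the titanocene(III)-mediated reductive epoxide opening with radical cyclisation of epoxy allyl and cinnamyl ethers to 3-hydroxymethyl-4-benzyl tetrahydrofurans. The oxolane (O1, C2, C3, C4, C5) closes in the 5-exo-trig mode by formation of C3–C4. C3 and C4 are both set under control of the existing C2 centre through a chair-like transition state in which the C2 aryl group is pseudo-equatorial: the C9 titanoxymethyl group on the radical carbon turns away from the aryl (2,3-trans) and the styryl arm lies pseudo-equatorial, which puts the benzyl group trans to the aryl and cis to C9. The step needs the cyclisation to be faster than capture of the C3 radical by titanium(III), which would end in β-elimination, and this is secured by the aryl-conjugated acceptor, which makes the closure fast and irreversible, and by the slow addition of titanium(III); the regioselectivity of the opening is secured by the greater stability of the secondary radical.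

Step 8
Reactants: 11 O-benzyl ether of the target
Product: 12 [(2R,3S,4S)-4-(3-hydroxy-4,5-dimethoxybenzyl)-2-(3,4,5-trimethoxyphenyl)oxolan-3-yl]methanol (target, CNP0121704.1)
Conditions: H2 (1 atm), 10% Pd/C, EtOAc, rt, stopped at full conversion
Reagents that add atoms: none
Why: Catalytic hydrogenolysis of the aryl benzyl ether over Pd/C in neutral ethyl acetate at atmospheric pressure is much faster than cleavage of the cyclic benzylic C2–O1 bond, so the phenol should be released without touching the ring or any stereocentre.

Compound list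
1 | 3-hydroxy-4,5-dimethoxybenzaldehyde | COc1cc(C=O)cc(O)c1OC | starting material
2 | 3-(benzyloxy)-4,5-dimethoxybenzaldehyde | COc1cc(C=O)cc(OCc2ccccc2)c1OC | intermediate
3 | vinylmagnesium bromide | C=C[Mg]Br | starting material
4 | rac-1-[3-(benzyloxy)-4,5-dimethoxyphenyl]prop-2-en-1-ol | C=CC(O)c1cc(OC)c(OC)c(OCc2ccccc2)c1 | intermediate
5 | 1-(benzyloxy)-5-[(1E)-3-bromoprop-1-en-1-yl]-2,3-dimethoxybenzene | COc1cc(/C=C/CBr)cc(OCc2ccccc2)c1OC | intermediate
6 | 3,4,5-trimethoxybenzaldehyde | COc1cc(C=O)cc(OC)c1OC | starting material
7 | rac-1-(3,4,5-trimethoxyphenyl)prop-2-en-1-ol | C=CC(O)c1cc(OC)c(OC)c(OC)c1 | intermediate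
8 | (S)-[(2R)-oxiran-2-yl](3,4,5-trimethoxyphenyl)methanol | O[C@@H](c1cc(OC)c(OC)c(OC)c1)[C@H]1CO1 | intermediate
9 | (2R)-2-[(S)-{[(2E)-3-[3-(benzyloxy)-4,5-dimethoxyphenyl]prop-2-en-1-yl]oxy}(3,4,5-trimethoxyphenyl)methyl]oxirane | COc1cc(/C=C/CO[C@@H](c2cc(OC)c(OC)c(OC)c2)[C@H]2CO2)cc(OCc2ccccc2)c1OC | intermediate
10 | cyclised bis-titanium(IV) species: C9 alkoxide and C7′ benzyl anion of 11, each bound to a Cp2TiCl unit (written as ions) | COc1cc([CH-][C@@H]2CO[C@@H](c3cc(OC)c(OC)c(OC)c3)[C@@H]2C[O-])cc(OCc2ccccc2)c1OC.[Ti+4].[Ti+4].[Cl-].[Cl-].c1cc[cH-]c1.c1cc[cH-]c1.c1cc[cH-]c1.c1cc[cH-]c1 | intermediate (not isolated)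
11 | [(2R,3S,4S)-4-[3-(benzyloxy)-4,5-dimethoxybenzyl]-2-(3,4,5-trimethoxyphenyl)oxolan-3-yl]methanol | COc1cc(C[C@@H]2CO[C@@H](c3cc(OC)c(OC)c(OC)c3)[C@@H]2CO)cc(OCc2ccccc2)c1OC | intermediate
12 | [(2R,3S,4S)-4-(3-hydroxy-4,5-dimethoxybenzyl)-2-(3,4,5-trimethoxyphenyl)oxolan-3-yl]methanol | COc1cc(C[C@@H]2CO[C@@H](c3cc(OC)c(OC)c(OC)c3)[C@@H]2CO)cc(O)c1OC | target

Total step count: 8
Longest linear sequence: 6 steps (steps 1, 2, 3, 6, 7, 8, from 1 to 12)

Steps most likely to fail

Step 7. The C3 radical may be captured by a second titanium(III) before it cyclises, which ends in β-elimination and loss of the oxygen, or the oxirane may open too slowly for the chain of events to stay clean. The fallback sets out from 9 and generates the same C3 radical by a tin hydride chain instead of by reductive epoxide opening. The oxirane of 9 is opened at its terminal carbon with benzoic acid (Bu4NBr cat., MeCN, 80 °C) to give the C9 benzoate with a free C3 hydroxyl, (2R,3S)-3-(cinnamyloxy)-2-hydroxy-3-(3,4,5-trimethoxyphenyl)propyl benzoate F1. This hydroxyl is converted with 1,1′-thiocarbonyldiimidazole (DMAP cat., toluene, 70 °C) into the O-imidazole-1-carbothioate F2. Slow addition of Bu3SnH/AIBN in refluxing benzene (Barton–McCombie-type C–O homolysis followed by the same 5-exo closure onto the styrene, with hydrogen transfer from tin to C7′) should give the cyclised C9 benzoate F3. Methanolysis (K2CO3, MeOH, rt) brings the material back to the route at 11.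

Step 5. Discrimination between the two enantiomers of 7 may be incomplete, so that the slow enantiomer is co-epoxidised as conversion rises and the enantiomeric purity of 8 is too low. The fallback sets out from 7 and separates the selection of the enantiomer from the epoxidation. Lipase-catalysed acylation (immobilised Candida antarctica lipase B, vinyl acetate, MTBE, rt) is expected to acylate the (R)-alcohol and leave (S)-7, giving (R)-1-(3,4,5-trimethoxyphenyl)prop-2-en-1-yl acetate F4. Methanolysis (K2CO3, MeOH, 0 °C) releases (R)-1-(3,4,5-trimethoxyphenyl)prop-2-en-1-ol F5. Epoxidation of F5 with Ti(OiPr)4, L-(+)-DIPT and t-BuOOH, now as the matched pair and run to full conversion, comes back to the route at 8.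

Step 6. Silver-assisted ionisation of 5 may lead to attack at the benzylic terminus (branched ether) or to loss of the bromide by hydrolysis and self-condensation, and the hindered hydroxyl of 8 may react too slowly. The fallback sets out from 4 and 8 and replaces the halide displacement by a palladium-catalysed allylic etherification. Alcohol 4 is converted with Boc2O (DMAP cat., CH2Cl2, 0 °C) into tert-butyl 1-[3-(benzyloxy)-4,5-dimethoxyphenyl]prop-2-en-1-yl carbonate F6. Treatment of F6 with 8 under Pd2(dba)3/dppb in THF at 60 °C (Tsuji–Trost O-allylation under neutral conditions: the π-allyl complex is attacked at its unhindered terminus by the alcohol, which the tert-butoxide released on decarboxylation deprotonates) should give the linear (E)-ether and comes back to the route at 9. The isolated oxirane is not expected to react with palladium(0).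

Further compounds
F1 | step 7 | (2R,3S)-3-{[(2E)-3-[3-(benzyloxy)-4,5-dimethoxyphenyl]prop-2-en-1-yl]oxy}-2-hydroxy-3-(3,4,5-trimethoxyphenyl)propyl benzoate | COc1cc(/C=C/CO[C@@H](c2cc(OC)c(OC)c(OC)c2)[C@H](O)COC(=O)c2ccccc2)cc(OCc2ccccc2)c1OC
F2 | step 7 | (2R,3S)-3-{[(2E)-3-[3-(benzyloxy)-4,5-dimethoxyphenyl]prop-2-en-1-yl]oxy}-2-[(1H-imidazol-1-ylcarbonothioyl)oxy]-3-(3,4,5-trimethoxyphenyl)propyl benzoate | COc1cc(/C=C/CO[C@@H](c2cc(OC)c(OC)c(OC)c2)[C@H](OC(=S)n2ccnc2)COC(=O)c2ccccc2)cc(OCc2ccccc2)c1OC
F3 | step 7 | [(2R,3S,4S)-4-[3-(benzyloxy)-4,5-dimethoxybenzyl]-2-(3,4,5-trimethoxyphenyl)oxolan-3-yl]methyl benzoate | COc1cc(C[C@@H]2CO[C@@H](c3cc(OC)c(OC)c(OC)c3)[C@@H]2COC(=O)c2ccccc2)cc(OCc2ccccc2)c1OC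
F4 | step 5 | (R)-1-(3,4,5-trimethoxyphenyl)prop-2-en-1-yl acetate | C=C[C@@H](OC(C)=O)c1cc(OC)c(OC)c(OC)c1
F5 | step 5 | (R)-1-(3,4,5-trimethoxyphenyl)prop-2-en-1-ol | C=C[C@@H](O)c1cc(OC)c(OC)c(OC)c1
F6 | step 6 | tert-butyl 1-[3-(benzyloxy)-4,5-dimethoxyphenyl]prop-2-en-1-yl carbonate (racemic) | C=CC(OC(=O)OC(C)(C)C)c1cc(OC)c(OC)c(OCc2ccccc2)c1
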